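The numbers in the tables were generated by integration for substances that don't exist, noise included.

I decide to follow one molecule of coupling partner and not one of starting material, because its charge of 0.333 M is smaller than the 0.37 M of starting material. That makes it the limiting reagent, and by the listed steps target can reach at most 90.0% of the starting material charged. Each such molecule comes to a fork: on catalyst intermediate A it gives target, on catalyst intermediate B second product.

| flask | starting material | second substrate | coupling partner | capture agent | free catalyst | remark | time |
|---|---|---|---|---|---|---|---|
| west | 0.37 M | 0.18 M (fed, over 8.0 h) | 0.333 M | 0.037 M | 3.7 mM | run made earlier; the fed solution adds 0.50 times the starting volume |  |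
| south-east | 0.37 M | 0.74 M (fed, over 8.0 h) | 0.333 M | 0.037 M | 3.7 mM | run made earlier; the fed solution adds 0.50 times the starting volume |  |
| flask | 0.37 M | 0.370 M (fed, over 8.0 h) | 0.333 M | 0.0370 M | 3.7 mM | the fed solution adds 0.50 times the starting volume | 15 h |

| run | time / h | target / % | starting material / % |
|---|---|---|---|
| west | 0.667 | 50 | 48 |
| west | 1.33 | 64 | 33 |
| west | 2.00 | 73 | 26 |
| west | 3.00 | 80 | 24 |
| west | 5.00 | 83 | 17 |
| west | 10.0 | 84 | 13 |
| south-east | 1.50 | 67 | 33 |
| south-east | 3.00 | 77 | 23 |
| south-east | 5.00 | 81 | 22 |
| south-east | 6.00 | 80 | 19 |
| south-east | 8.00 | 79 | 19 |
| south-east | 10.0 | 82 | 21 |

(each reading ± 1.5 percentage points)

1. amount of target in the flask at 15 h, in percent of the starting material charged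
2. amount of starting material in the flask at 15 h, in percent of the starting material charged

- for target the crystals are counted in
- charges are per starting volume, the dose included; the dosed solution carries all of it
- as a solid, counted per litre of solution: crystals
- on the list of suspects stand: starting material + free catalyst <-> catalyst intermediate A; coupling partner + catalyst intermediate A -> free catalyst + target; second substrate + free catalyst <-> catalyst intermediate B; coupling partner + catalyst intermediate B -> free catalyst + second product; crystals <-> target; catalyst intermediate A + capture agent -> trapped intermediate

The west run and the south-east run differ in their second substrate, 0.18 M against 0.74 M. Their last two target readings, set against that ceiling, give the west run 92.8% and the south-east run 89.4%. Both stand near that ceiling, and the south-east share reads 3.4 percentage points lower; with the scatter these readings carry, I take that gap as a larger part of the coupling partner leaving by the second branch in the south-east run than in the west run. The flask's dose is twice the west dose and half the south-east dose, so I take the mean of the two for its target share, the part of the coupling partner charged that ends as target: 91.1%. That gives me target 82.0%. Late readings of target and starting material add up to about the whole charge, 100% in the west run at 5.00 h, so I expect starting material 18.0% in the flask.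

The forecast says target 82.5% and starting material 16.5%, on the grounds that the flask's dose lies between the two runs and “the effect looks sublinear”; my target stands 0.5 points below its target, and my starting material stands 1.5 points above its starting material.

The flask gives target 82.3% and starting material 17.2%.

    starting material + free catalyst ⇌ catalyst intermediate A (K = 2.70 /M, k = 1200 /M/h)
    coupling partner + catalyst intermediate A → free catalyst + target (k = 1200 /M/h)
    second substrate + free catalyst ⇌ catalyst intermediate B (K = 2.90 /M, k = 39.0 /M/h)
    coupling partner + catalyst intermediate B → free catalyst + second product (k = 930 /M/h)
    crystals ⇌ target, rate k5*(cs5 - [target]) while solid is left; crystals form when [target] > cs5 (solubility = 0.130 M, k = 12.0 /h)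
    catalyst intermediate A + capture agent → trapped intermediate (k = 13.0 /M/h)

The flask's target share comes to 91.4%, beside the 91.1% I carried. In the neighbouring flask with 0.13 M of coupling partner, all else as in the recipe, the charge allows 35.1%, so the carried share gives target 32.0%. That neighbour holds target 33.8%, starting material 65.4% and second product 0.00328 M, with coupling partner at 0% of its charge, and its target share, higher than the flask's, is 96.3%.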